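Follow one substrate molecule.

| flask | substrate | activator | remark | time |
|---|---|---|---|---|
| beta | 0.0050 M | 0.021 M | run made earlier |  |
| delta | 0.017 M | 0.021 M | run made earlier |  |
| gamma | 0.020 M | 0.030 M | run made earlier |  |
| elm | 0.0060 M | 0.0300 M |  | 25 h |
| cedar | 0.020 M | 0.0210 M |  | 25 h |
| alder | 0.010 M | 0.0800 M |  | 25 h |
| birch | 0.010 M | 0.00800 M |  | 25 h |
| ash | 0.010 M | 0.0150 M |  | 25 h |

| run | time / h | ring / % | substrate / % |
|---|---|---|---|
| beta | 1.50 | 13.2 | 30.9 |
| beta | 4.00 | 41.2 | 6.3 |
| beta | 8.00 | 64.0 | 0.3 |
| beta | 12.0 | 70.8 | 0.2 |
| beta | 20.0 | 73.2 | 0 |
| delta | 4.00 | 25.4 | 4.9 |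
| delta | 8.00 | 38.6 | 0.7 |
| delta | 10.0 | 41.4 | 0.3 |
| delta | 15.0 | 43.4 | 0 |
| delta | 20.0 | 43.9 | 0 |
| gamma | 1.50 | 11.2 | 15.3 |
| gamma | 4.00 | 30.8 | 1.9 |
| gamma | 8.00 | 42.8 | 0.5 |
| gamma | 12.0 | 46.0 | 0 |
| gamma | 20.0 | 47.3 | 0 |

(readings scatter by 0.3 percentage points)

- in percentages every species weighs as the substrate in it: one open dimer or self-condensation product counts as two
- candidate steps: 2 substrate -> self-condensation product; substrate + activated form -> open dimer; substrate + activator -> activated form; activated form -> ring

- ranking by amount of ring, in percent of the substrate charged, from high to low, at 25 h (elm / cedar / alder / birch / ash)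
- the amount of ring, in percent of the substrate charged of the flask you put first, at 25 h
- the amount of ring, in percent of the substrate charged of the flask you put last, at 25 h

The candidate steps give it a fork. It takes up activator, at a rate that goes with the activator concentration, and the activated form closes to ring. Or, before or after activation, it meets more substrate, at a rate that goes with the substrate concentration, and ends in self-condensation product or open dimer. So I expect the odds of ring, ring over the rest of the substrate charged, to go with e, the charged activator over the charged substrate.

I test this on the last readings, where ring has nearly stopped: delta moves from 43.4% to 43.9%. Odds divided by e give 0.650 for beta, 0.633 for delta and 0.598 for gamma, with mean 0.627. I carry this mean s, the ring odds per equivalent of activator, a kind of selectivity factor.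

The ring fraction is then se over one plus se. My reckoning gives alder 83.4%, elm 75.8%, ash 48.5%, cedar 39.7% and birch 33.4%.

The weak link is cedar against birch, since s spreads between the runs. So I reforge it: the lowest s on cedar gives 38.6%, still more than the highest s on birch, 34.2%. I commit to birch last.

The forecast says alder > elm > ash > birch > cedar, with 84% first and 39% last, and adds: “The birch/cedar order is close to a toss-up”. It differs from my reckoning in the last two places.

The simulation gives alder > elm > ash > cedar > birch, with 82.0% first and 36.5% last.

    2 substrate → self-condensation product (k = 0.430 M⁻¹ min⁻¹)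
    substrate + activated form → open dimer (k = 0.520 M⁻¹ min⁻¹)
    substrate + activator → activated form (k = 0.510 M⁻¹ min⁻¹)
    activated form → ring (k = 0.00580 min⁻¹)

Birch and cedar stand the other way round from the forecast: cedar holds 39.8% of ring and birch 36.5%. Alder stops short of full ring through the two side steps acting together: taking away the step to open dimer lifts alder from 82.0% to 90.4%, and taking away self-condensation lifts it to 89.5%. Birch's own ring odds per equivalent come to 0.719, more than the carried 0.627. For the neighbour of birch with 0.0048 M of activator, s gives 23.1%, and that flask holds 25.3% of ring.

The earlier runs and the new flask were generated by integration for substances that don't exist; the scatter is artificial.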